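The C1–C6 oxirane of the 7-oxabicyclo[4.1.0]heptene core, flanked by the C4=C5 alkene, is treated as the contracted form of a peroxide bridging C1 and C4. This leads back to the cyclohexadiene C1=C6–C5=C4 and O2. One sensitised singlet-oxygen [4+2] forms both C–O bonds (C1–O, C4–O), closes the 2,3-dioxabicyclo[2.2.2]octene and sets C1 and C4 on the face opposite the C2/C3 oxygens; PPh3 then collapses the bridge to the vinyl epoxide. The precursor is the cis-C2,C3-bis(TBS) ether of the diene bearing CH2OBz at C1, derived from the commercial bromobenzene cis-dihydrodiol. C3 is inverted late by Mitsunobu benzoylation and C2 is acetylated.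

Key step: step 4

Remarks on the chemistry

- Locants: in the discussion C1 is the ring carbon bearing CH2OBz, C2 the future CHOAc, C3 the future CHOBz, C4 and C5 the remaining sp2 carbons of the target, and C6 the oxirane CH. Systematic names use their own locants; in 9, name locants 7 and 8 are C2 and C3.
- Stereochemical bookkeeping: with the ring drawn C1→C6 anticlockwise, the target has the oxirane oxygen up, the C2 acetate down and the C3 benzoate up. Diol 1 has both oxygens down. C2 is therefore never touched, oxygen must enter from the top face, and C3 is inverted once. All structures are consistent with this and none needed correcting.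
- Descriptor changes at C1 (R in 11 and 13, S in 10 and 15) and at the carbinol carbon next to the ring substituent (S in 3, R in 5 and 7) come from changed CIP priorities, not from any change in geometry.
- Precursor design: silyl ethers are used instead of an acetal because the vinyl epoxide formed after the key step tolerates buffered fluoride but not the acid needed for acetal cleavage. Two TBS groups on one face shield both diene termini. The benzoate is installed before photooxygenation, so no free allylic alcohol is exposed to singlet oxygen and no acylation is needed next to the peroxide.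

Step 1
Reactants: 1 (1S,2S)-3-bromocyclohexa-3,5-diene-1,2-diol; 2 tert-butyldimethylsilyl trifluoromethanesulfonate
Product: 3 (5S,6S)-1-bromo-5,6-bis[(tert-butyldimethylsilyl)oxy]cyclohexa-1,3-diene
Conditions: TBSOTf (2.4 equiv), 2,6-lutidine (3 equiv), CH2Cl2, −40 → 0 °C
Reagents that add atoms: tert-butyldimethylsilyl trifluoromethanesulfonate, CC(C)(C)[Si](C)(C)OS(=O)(=O)C(F)(F)F
Why: O-silylation with a silyl triflate and a hindered base should cap both secondary hydroxyls quickly at low temperature, before the acid-sensitive diene diol can dehydrate to a phenol, and it touches no stereocentre.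

Step 2
Reactants: 3 (5S,6S)-1-bromo-5,6-bis[(tert-butyldimethylsilyl)oxy]cyclohexa-1,3-diene; 4 (tributylstannyl)methanol
Product: 5 [(5S,6R)-5,6-bis[(tert-butyldimethylsilyl)oxy]cyclohexa-1,3-dien-1-yl]methanol
Conditions: Pd(PPh3)4 (5 mol %), degassed 1,4-dioxane, 90 °C
Reagents that add atoms: (tributylstannyl)methanol, CCCC[Sn](CCCC)(CCCC)CO
Why: Stille coupling, in which zerovalent palladium inserts into the alkenyl C–Br bond, the α-oxygenated CH2OH group transfers from tin in preference to butyl, and reductive elimination forms the C1–CH2OH bond without affecting C2 or C3.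

Step 3
Reactants: 5 [(5S,6R)-5,6-bis[(tert-butyldimethylsilyl)oxy]cyclohexa-1,3-dien-1-yl]methanol; 6 benzoyl chloride
Product: 7 [(5S,6R)-5,6-bis[(tert-butyldimethylsilyl)oxy]cyclohexa-1,3-dien-1-yl]methyl benzoate
Conditions: BzCl (1.2 equiv), Et3N, DMAP (cat.), CH2Cl2, 0 °C
Reagents that add atoms: benzoyl chloride, O=C(Cl)c1ccccc1
Why: DMAP-catalysed acylation (nucleophilic acyl substitution) of the only free, primary hydroxyl should be fast under basic, non-acidic conditions that the diene and silyl ethers tolerate, and creates no stereocentre.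

Step 4
Reactants: 7 [(5S,6R)-5,6-bis[(tert-butyldimethylsilyl)oxy]cyclohexa-1,3-dien-1-yl]methyl benzoate; 8 dioxygen
Product: 9 [(1R,4R,7S,8S)-7,8-bis[(tert-butyldimethylsilyl)oxy]-2,3-dioxabicyclo[2.2.2]oct-5-en-1-yl]methyl benzoate (peroxide bridge anti to both silyloxy groups)
Conditions: O2 (1 atm, bubbled), 5,10,15,20-tetraphenylporphyrin (1 mol %), white LED, CH2Cl2, −20 °C
Reagents that add atoms: dioxygen, O=O
Why: Triplet-excited tetraphenylporphyrin transfers its energy to O2, and the singlet oxygen so formed adds suprafacially across the ring-locked s-cis diene C1=C6–C5=C4 in a concerted [4+2] cycloaddition that makes the C1–O and C4–O bonds and leaves C5=C6. The closest known reaction type is the dye-sensitised photooxygenation of cyclohexa-1,3-dienes, including O-protected cis-cyclohexa-3,5-diene-1,2-diols, to 2,3-dioxabicyclo[2.2.2]oct-5-enes. The one new ring, the six-membered 1,2-dioxine (C1–O–O–C4–C5=C6), is closed by the intermolecular cycloaddition itself, both ring bonds forming in the same step, which turns the monocycle into the bicycle. The new stereocentres C1 and C4 are under substrate control: the two cis silyloxy groups at C2 and C3 cover one face, so O2 should approach from the other, and because the addition is suprafacial the two C–O bonds are necessarily cis to each other, giving (1R,4R). The step needs facial selectivity and [4+2] over ene chemoselectivity; the first is secured by the bulky cis-bis(TBS) ether flanking both diene termini, the second by the planar cisoid diene, which undergoes cycloaddition much faster than hydrogen abstraction from CH2OBz or C2–H, and the low temperature keeps the endoperoxide from rearranging.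

Step 5
Reactants: 9 [(1R,4R,7S,8S)-7,8-bis[(tert-butyldimethylsilyl)oxy]-2,3-dioxabicyclo[2.2.2]oct-5-en-1-yl]methyl benzoate
Product: 10 [(1S,2S,3S,6S)-2,3-bis[(tert-butyldimethylsilyl)oxy]-7-oxabicyclo[4.1.0]hept-4-en-1-yl]methyl benzoate
Conditions: PPh3 (1.1 equiv), CH2Cl2, −20 → 0 °C
Reagents that add atoms: none
Why: Phosphine deoxygenation of an unsaturated bicyclic endoperoxide to a vinyl epoxide, in which phosphorus attacks the peroxide oxygen on secondary C4 (the one on C1 is screened by the quaternary centre and its CH2OBz group), the weak O–O bond breaks, and the C1 oxygen closes onto C6 on the same face as the departing C4–O–P group (syn SN2′) with loss of Ph3P=O, so that the C1–O bond and its configuration are kept, C6 is set cis to it within the fused oxirane, the C4 stereocentre disappears and the alkene moves to C4=C5.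

Step 6
Reactants: 10 [(1S,2S,3S,6S)-2,3-bis[(tert-butyldimethylsilyl)oxy]-7-oxabicyclo[4.1.0]hept-4-en-1-yl]methyl benzoate
Product: 11 [(1R,2S,3S,6S)-2,3-dihydroxy-7-oxabicyclo[4.1.0]hept-4-en-1-yl]methyl benzoate
Conditions: TBAF (3 equiv), AcOH (3 equiv), THF, 0 °C → rt
Reagents that add atoms: none
Why: Fluoride-induced cleavage of both silyl ethers, driven by Si–F bond formation and buffered with acetic acid so that no free alkoxide persists to trigger Payne rearrangement of the C2 oxygen onto the oxirane or benzoyl migration, while nothing acidic enough to open the vinyl epoxide is present and no stereocentre is affected.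

Step 7
Reactants: 11 [(1R,2S,3S,6S)-2,3-dihydroxy-7-oxabicyclo[4.1.0]hept-4-en-1-yl]methyl benzoate; 12 benzoic acid
Product: 13 [(1R,2S,3R,6S)-3-(benzoyloxy)-2-hydroxy-7-oxabicyclo[4.1.0]hept-4-en-1-yl]methyl benzoate
Conditions: PPh3 (1.3 equiv), DIAD (1.3 equiv), BzOH (1.3 equiv), THF, 0 °C → rt
Reagents that add atoms: benzoic acid, O=C(O)c1ccccc1
Why: Mitsunobu reaction, in which the allylic, less hindered C3 hydroxyl is activated as its oxyphosphonium ion and displaced by benzoate with SN2 inversion, setting C3 as R (benzoate trans to the C2 oxygen and cis to the oxirane), whereas the C2 hydroxyl next to quaternary C1 is too hindered for substitution and, being cis to the C3 oxygen, cannot close an epoxide onto the activated carbon.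

Step 8
Reactants: 13 [(1R,2S,3R,6S)-3-(benzoyloxy)-2-hydroxy-7-oxabicyclo[4.1.0]hept-4-en-1-yl]methyl benzoate; 14 acetic anhydride
Product: 15 [(1S,2S,3R,6S)-2-(acetyloxy)-3-(benzoyloxy)-7-oxabicyclo[4.1.0]hept-4-en-1-yl]methyl benzoate
Conditions: Ac2O (2 equiv), pyridine, DMAP (cat.), CH2Cl2, 0 °C → rt
Reagents that add atoms: acetic anhydride, CC(=O)OC(C)=O
Why: DMAP-catalysed O-acetylation (nucleophilic acyl substitution) of the remaining secondary hydroxyl takes place at oxygen and so retains the C2 configuration, and the mildly basic medium should leave the vinyl epoxide and both benzoates intact.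

Compound list

1 | (1S,2S)-3-bromocyclohexa-3,5-diene-1,2-diol | BrC1=CC=C[C@H](O)[C@@H]1O | starting material
2 | tert-butyldimethylsilyl trifluoromethanesulfonate | CC(C)(C)[Si](C)(C)OS(=O)(=O)C(F)(F)F | starting material
3 | (5S,6S)-1-bromo-5,6-bis[(tert-butyldimethylsilyl)oxy]cyclohexa-1,3-diene | BrC1=CC=C[C@H](O[Si](C)(C)C(C)(C)C)[C@@H]1O[Si](C)(C)C(C)(C)C | intermediate
4 | (tributylstannyl)methanol | CCCC[Sn](CCCC)(CCCC)CO | starting material
5 | [(5S,6R)-5,6-bis[(tert-butyldimethylsilyl)oxy]cyclohexa-1,3-dien-1-yl]methanol | OCC1=CC=C[C@H](O[Si](C)(C)C(C)(C)C)[C@@H]1O[Si](C)(C)C(C)(C)C | intermediate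
6 | benzoyl chloride | O=C(Cl)c1ccccc1 | starting material
7 | [(5S,6R)-5,6-bis[(tert-butyldimethylsilyl)oxy]cyclohexa-1,3-dien-1-yl]methyl benzoate | O=C(OCC1=CC=C[C@H](O[Si](C)(C)C(C)(C)C)[C@@H]1O[Si](C)(C)C(C)(C)C)c1ccccc1 | intermediate
8 | dioxygen | O=O | starting material
9 | [(1R,4R,7S,8S)-7,8-bis[(tert-butyldimethylsilyl)oxy]-2,3-dioxabicyclo[2.2.2]oct-5-en-1-yl]methyl benzoate | O=C(OC[C@]12OO[C@H](C=C1)[C@H](O[Si](C)(C)C(C)(C)C)[C@@H]2O[Si](C)(C)C(C)(C)C)c1ccccc1 | intermediate
10 | [(1S,2S,3S,6S)-2,3-bis[(tert-butyldimethylsilyl)oxy]-7-oxabicyclo[4.1.0]hept-4-en-1-yl]methyl benzoate | CC(C)(C)[Si](C)(C)O[C@H]1[C@@H](O[Si](C)(C)C(C)(C)C)C=C[C@@H]2O[C@@]21COC(=O)c1ccccc1 | intermediate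
11 | [(1R,2S,3S,6S)-2,3-dihydroxy-7-oxabicyclo[4.1.0]hept-4-en-1-yl]methyl benzoate | O[C@H]1[C@@H](O)C=C[C@@H]2O[C@@]21COC(=O)c1ccccc1 | intermediate
12 | benzoic acid | O=C(O)c1ccccc1 | starting material
13 | [(1R,2S,3R,6S)-3-(benzoyloxy)-2-hydroxy-7-oxabicyclo[4.1.0]hept-4-en-1-yl]methyl benzoate | O[C@H]1[C@H](OC(=O)c2ccccc2)C=C[C@@H]2O[C@@]21COC(=O)c1ccccc1 | intermediate
14 | acetic anhydride | CC(=O)OC(C)=O | starting material
15 | [(1S,2S,3R,6S)-2-(acetyloxy)-3-(benzoyloxy)-7-oxabicyclo[4.1.0]hept-4-en-1-yl]methyl benzoate | CC(=O)O[C@H]1[C@H](OC(=O)c2ccccc2)C=C[C@@H]2O[C@@]21COC(=O)c1ccccc1 | target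

Total step count: 8. Longest linear sequence: 8 steps (1 → 15).

Steps most likely to fail

Step 5. The phosphine may be delivered to the oxygen on C1, or the two P–O bonded forms may interconvert, so that the C4 oxygen closes onto C5 and the oxirane forms at the wrong pair of carbons with the alkene at C1=C6. The fallback sets out from 9. The O–O bond would be reduced with thiourea (MeOH, 0 °C → rt) to the cis-ene-1,4-diol [(1R,4R,5S,6S)-5,6-bis[(tert-butyldimethylsilyl)oxy]-1,4-dihydroxycyclohex-2-en-1-yl]methyl benzoate F1, which keeps both new oxygens on the top face. A Mitsunobu-type cyclodehydration (PPh3, DIAD, THF, 0 °C, no acid partner) can turn only the secondary C4 hydroxyl into an oxyphosphonium leaving group, since the tertiary C1 hydroxyl cannot be activated. The C1 oxygen must then act as the nucleophile and should close onto C6 by the same syn SN2′ path, coming back to the route at 10.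

Step 7. Activation of the cis-diol may stall as a cyclic dioxaphosphorane or occur at the wrong oxygen, or benzoate may be delivered with allylic transposition (SN2′ at C5). The fallback sets out from 11 and separates activation from displacement. Chemoselective sulfonylation of the less hindered allylic hydroxyl (MsCl 1.05 equiv, 2,4,6-collidine, CH2Cl2, −20 °C) should give the C3 mesylate [(1R,2S,3S,6S)-2-hydroxy-3-(methylsulfonyloxy)-7-oxabicyclo[4.1.0]hept-4-en-1-yl]methyl benzoate F2. Direct SN2 displacement with cesium benzoate (CsO2CPh) and 18-crown-6 in toluene at rt to 40 °C then inverts C3 and comes back to the route at 13. The cis C2 hydroxyl cannot displace the mesylate intramolecularly.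

Step 2. Transfer of the sp3 hydroxymethyl group from tin may be slow, allowing protodebromination, butyl transfer, or thermal dimerisation and aromatisation of the diene at the temperature required. The fallback sets out from 3. Methoxycarbonylation (PdCl2(PPh3)2 5 mol %, CO 1 atm, MeOH, Et3N, DMF, 60 °C) should give the dienoate methyl (5S,6R)-5,6-bis[(tert-butyldimethylsilyl)oxy]cyclohexa-1,3-diene-1-carboxylate F3. 1,2-Reduction of the ester with i-Bu2AlH (2.2 equiv, CH2Cl2, −78 °C) then comes back to the route at 5.

The cycloaddition of step 4 rests on the closest precedent and is judged less likely to fail than these three.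

Further compounds

F1 | step 5 | [(1R,4R,5S,6S)-5,6-bis[(tert-butyldimethylsilyl)oxy]-1,4-dihydroxycyclohex-2-en-1-yl]methyl benzoate | O=C(OC[C@]1(O)C=C[C@@H](O)[C@H](O[Si](C)(C)C(C)(C)C)[C@@H]1O[Si](C)(C)C(C)(C)C)c1ccccc1
F2 | step 7 | [(1R,2S,3S,6S)-2-hydroxy-3-(methylsulfonyloxy)-7-oxabicyclo[4.1.0]hept-4-en-1-yl]methyl benzoate | O[C@H]1[C@@H](OS(C)(=O)=O)C=C[C@@H]2O[C@@]21COC(=O)c1ccccc1
F3 | step 2 | methyl (5S,6R)-5,6-bis[(tert-butyldimethylsilyl)oxy]cyclohexa-1,3-diene-1-carboxylate | COC(=O)C1=CC=C[C@H](O[Si](C)(C)C(C)(C)C)[C@@H]1O[Si](C)(C)C(C)(C)C
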